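**Retrosynthesis**
1. Target 29 comes from global hydrogenolysis of the 18-benzyl-protected 28: 15 ArOBn, C1-OBn, C2-OBn and the ring-C CO2Bn.
2. The 4,6-(S)-HHDP ring (11-membered) of 28 comes from Ullmann coupling of the 4,6-bis(2-iodogalloyl) diester 27, which comes from diol 26, which comes from 25 by benzylidene removal.
3. The 3,5-A/B (11-membered) and B/C (10-membered) macrolactone biaryls of the nonahydroxyterphenoyl (NHTP) unit in 25 come from one new step: Pd-catalysed double dehydrogenative macrocyclisation of three plain perbenzylgalloyl units in 24 (ring A on O5, ring B on O3, ring C on C1).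
4. 24 is a C-aryl glucitol. The aryl–C1 bond comes from ArLi addition to lactol 14, C1 (S) is set by oxidation then chelation-controlled reduction, and the ring-C CO2H is unmasked from an aldehyde acetal.
5. Phenyl thioglucoside 10 supplies the sugar and methyl gallate supplies all the aryl units. Rings form in this order: aryl–C1 bond, NHTP macrocycles, HHDP.

Assumptions:
- The target SMILES has no biaryl axis descriptors, so I assume the natural (S)-configured HHDP and NHTP axes.
- The hydroxy-acid (C1-OH, ring-C CO2H) is assumed to stay open as drawn.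
- NaH/BnBr at 2-OH of the 4,6-benzylidene thioglucoside is assumed to be mainly 2-selective, with the 3-O isomer separable.

**Route**

Step 1
Reactants: 1 methyl gallate
Product: 2 methyl 3,4,5-tris(benzyloxy)benzoate
Conditions: BnBr (3.5 equiv), K2CO3, DMF, 60 °C
Reagents that add atoms: BnBr, BrCc1ccccc1
Why: Williamson etherification protects all three phenols as benzyl ethers.

Step 2
Reactants: 2
Product: 3 3,4,5-tris(benzyloxy)benzoic acid
Conditions: LiOH·H2O, THF/MeOH/H2O, 50 °C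
Reagents that add atoms: water, O
Why: Saponification of an unhindered methyl ester.

Step 3
Reactants: 2
Product: 4 methyl 3,4,5-tris(benzyloxy)-2-iodobenzoate
Conditions: NIS, cat. TFA, MeCN, 50 °C
Reagents that add atoms: NIS, O=C1CCC(=O)N1I (supplies I)
Why: Electrophilic aromatic iodination at the only free positions, which are ortho to the ester and equivalent by symmetry.

Step 4
Reactants: 4
Product: 5 3,4,5-tris(benzyloxy)-2-iodobenzoic acid
Conditions: LiOH·H2O, THF/MeOH/H2O, 50 °C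
Reagents that add atoms: water, O
Why: Saponification.

Step 5
Reactants: 2
Product: 6 [3,4,5-tris(benzyloxy)phenyl]methanol
Conditions: LiAlH4, THF, 0 °C
Reagents that add atoms: none
Why: Ester reduction to the primary alcohol; benzyl ethers are untouched.

Step 6
Reactants: 6
Product: 7 3,4,5-tris(benzyloxy)benzaldehyde
Conditions: MnO2, CH2Cl2, rt
Reagents that add atoms: none
Why: Chemoselective oxidation of a benzylic alcohol to the aldehyde.

Step 7
Reactants: 7
Product: 8 2-bromo-3,4,5-tris(benzyloxy)benzaldehyde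
Conditions: Br2, NaOAc, AcOH/CH2Cl2, 0 °C to rt
Reagents that add atoms: Br2, BrBr (supplies Br)
Why: Electrophilic bromination of the electron-rich ring ortho to CHO.

Step 8
Reactants: 8
Product: 9 2-bromo-3,4,5-tris(benzyloxy)benzaldehyde dimethyl acetal
Conditions: HC(OMe)3, cat. TsOH, MeOH, rt
Reagents that add atoms: trimethyl orthoformate, COC(OC)OC (supplies the two OMe groups)
Why: Acetalisation masks the carbonyl so the aryl bromide can be lithiated; this acetal later becomes ring-C CO2Bn.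

Step 9
Reactants: 10 phenyl 1-thio-β-D-glucopyranoside (commercial)
Product: 11 phenyl 4,6-O-[(R)-benzylidene]-1-thio-β-D-glucopyranoside
Conditions: PhCH(OMe)2, CSA, MeCN, 40 °C
Reagents that add atoms: benzaldehyde dimethyl acetal, COC(OC)c1ccccc1
Why: Transacetalisation gives the thermodynamic (R) trans-fused 4,6-dioxane, which protects O4/O6 and leaves O5 to be revealed later.

Step 10
Reactants: 11
Product: 12 phenyl 2-O-benzyl-4,6-O-benzylidene-1-thio-β-D-glucopyranoside
Conditions: NaH (1.0 equiv), BnBr, DMF, 0 °C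
Reagents that add atoms: BnBr, BrCc1ccccc1
Why: The most acidic 2-OH is alkylated preferentially; the minor 3-O-Bn isomer is removed by chromatography.

Step 11
Reactants: 12
Product: 13 phenyl 2-O-benzyl-3-O-TBS-4,6-O-benzylidene-1-thio-β-D-glucopyranoside
Conditions: TBSOTf, 2,6-lutidine, CH2Cl2, 0 °C
Reagents that add atoms: TBSOTf, CC(C)(C)[Si](C)(C)OS(=O)(=O)C(F)(F)F
Why: Silylation of the remaining hindered OH; the resulting ether resists ArLi and can be removed later without touching esters.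

Step 12
Reactants: 13
Product: 14 2-O-benzyl-3-O-TBS-4,6-O-benzylidene-D-glucopyranose (anomeric mixture)
Conditions: NBS, acetone/H2O (9:1), 0 °C
Reagents that add atoms: water, O
Why: Thioglycoside hydrolysis by bromonium activation; the acetal and TBS ether survive.

Step 13
Reactants: 14; 9 (as ArLi, made from 9 with t-BuLi, THF, –78 °C)
Product: 15 1-C-aryl-2-O-benzyl-3-O-TBS-4,6-O-benzylidene-D-glucitol (C1 epimer mixture, 1R major; O5-OH free)
Conditions: 9 (3.3 equiv), t-BuLi (6.6 equiv), THF, –78 °C, 30 min; then 14, –78 to –40 °C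
Reagents that add atoms: none (the aryl group comes from 9)
Why: Li–Br exchange followed by 1,2-addition to the open-chain aldehyde form of the lactol; the new C1 centre is chelation-biased to R but the mixture is tolerated because C1 is reset in Steps 15–16.

Step 14
Reactants: 15; 3
Product: 16 O5 3,4,5-tris(benzyloxy)benzoate of 15
Conditions: EDC·HCl, DMAP, CH2Cl2, rt
Reagents that add atoms: none (the acyl group comes from 3)
Why: Steglich esterification goes at the accessible C5-OH, while the benzylic C1-OH, flanked by an ortho-disubstituted aryl group, is unreactive.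

Step 15
Reactants: 16
Product: 17 aryl C1 ketone
Conditions: DMP, NaHCO3, CH2Cl2, rt
Reagents that add atoms: none
Why: Dess–Martin oxidation erases the C1 epimer mixture; the buffer avoids epimerising C2.

Step 16
Reactants: 17
Product: 18 (1S)-alcohol
Conditions: Zn(BH4)2, Et2O/THF, –30 °C
Reagents that add atoms: none (hydride only)
Why: Hydride is delivered to the C1=O/O2-OBn Zn-chelate from the face bearing H2, which gives the (1S) alcohol required by the target; this is chelation-controlled reduction of an α-alkoxy ketone.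

Step 17
Reactants: 18
Product: 19 C1-O-benzyl ether
Conditions: NaH, BnBr, cat. TBAI, THF/DMF, 0 °C
Reagents that add atoms: BnBr, BrCc1ccccc1
Why: Williamson etherification blocks C1-OH so that it cannot form a hemiacetal or phthalide with the ortho carbonyl; no stereocentre is touched.

Step 18
Reactants: 19
Product: 20 ring-C aldehyde
Conditions: PPTS, acetone/H2O, 50 °C
Reagents that add atoms: water, O
Why: The electron-rich aryl dimethyl acetal hydrolyses much faster than the benzylidene or TBS ether under these mild conditions.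

Step 19
Reactants: 20
Product: 21 ring-C carboxylic acid
Conditions: NaClO2, NaH2PO4, 2-methyl-2-butene, t-BuOH/H2O, rt
Reagents that add atoms: NaClO2, [Na+].[O-]Cl=O (supplies O)
Why: Pinnick oxidation; the alkene scavenges HOCl so the arene is not chlorinated.

Step 20
Reactants: 21
Product: 22 ring-C benzyl ester
Conditions: BnBr, K2CO3, DMF, rt
Reagents that add atoms: BnBr, BrCc1ccccc1
Why: Carboxylate alkylation gives a hydrogenolysable ester whose carbonyl later directs C–H metalation.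

Step 21
Reactants: 22
Product: 23 3-OH compound
Conditions: TBAF, AcOH (1:1), THF, 0 °C to rt
Reagents that add atoms: none
Why: Buffered fluoride removes the silyl ether. Any 1,3-acyl shift from O5 to O3 is harmless because both positions carry the same acyl group at this stage.

Step 22
Reactants: 23; 3
Product: 24 3,5-di-O-(tribenzylgalloyl) C-aryl glucitol, the NHTP precursor
Conditions: 3, 2,4,6-Cl3C6H2COCl, Et3N, THF; then 23, DMAP, toluene, 60 °C
Reagents that add atoms: none (the acyl group comes from 3)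
Why: Yamaguchi esterification of the hindered secondary alcohol.

Step 23
Reactants: 24
Product: 25 NHTP macrocycle (two new biaryl axes, benzylidene intact)
Conditions: Pd(OAc)2 (30 mol %), Ag2CO3 (4 equiv), PivOH (1 equiv), DCE, 100 °C, 2 mM
Reagents that add atoms: none
Why: Proposed new method: ester-assisted concerted metalation–deprotonation at the ortho C–H of ring B, then at ring A (and then ring C), followed by C–C reductive elimination with Ag(I) reoxidising Pd(0), gives the two tetra-ortho-substituted biaryl macrolactones; the locked 1,3-dioxane and C3/C5 stereocentres allow only one axial sense of each 11-/10-membered bridge, so the natural atropisomers form. The closest known reactions are Pd(II)/Ag oxidative coupling of aryl benzoates to biaryl lactones and Cu/amine oxidative HHDP formation, but neither has been shown on perbenzylated galloyl esters to give NHTP.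

Step 24
Reactants: 25
Product: 26 4,6-diol
Conditions: TsOH·H2O, MeOH/CH2Cl2, rt
Reagents that add atoms: none
Why: Acid-catalysed transacetalisation releases O4 and O6; esters and benzyl ethers are stable.

Step 25
Reactants: 26; 5
Product: 27 4,6-bis(2-iodo-3,4,5-tribenzyloxybenzoate)
Conditions: 5 (2.6 equiv), 2,4,6-Cl3C6H2COCl, Et3N, THF; then 26, DMAP, toluene, 80 °C
Reagents that add atoms: none (the acyl groups come from 5)
Why: Yamaguchi double esterification of a primary and a hindered secondary alcohol.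

Step 26
Reactants: 27
Product: 28 perbenzylated target with 4,6-(S)-HHDP
Conditions: Cu powder (activated, 10 equiv), DMF, 120 °C
Reagents that add atoms: none
Why: Intramolecular Ullmann coupling; the 4,6-diester template on the sugar enforces the (S)-biaryl axis.

Step 27
Reactants: 28
Product: 29 target
Conditions: H2 (1 atm), Pd(OH)2/C, THF/MeOH (1:1), rt
Reagents that add atoms: none
Why: Hydrogenolysis of all benzyl ethers and the benzyl ester under neutral conditions leaves the C1 and C2 hydroxyls and the carboxylic acid free; no stereocentre is affected.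

**Compound list**
1 | methyl gallate | COC(=O)c1cc(O)c(O)c(O)c1 | starting material
2 | methyl 3,4,5-tris(benzyloxy)benzoate | COC(=O)c1cc(OCc2ccccc2)c(OCc2ccccc2)c(OCc2ccccc2)c1 | intermediate
3 | 3,4,5-tris(benzyloxy)benzoic acid | OC(=O)c1cc(OCc2ccccc2)c(OCc2ccccc2)c(OCc2ccccc2)c1 | intermediate
4 | methyl 3,4,5-tris(benzyloxy)-2-iodobenzoate | COC(=O)c1cc(OCc2ccccc2)c(OCc2ccccc2)c(OCc2ccccc2)c1I | intermediate
5 | 3,4,5-tris(benzyloxy)-2-iodobenzoic acid | OC(=O)c1cc(OCc2ccccc2)c(OCc2ccccc2)c(OCc2ccccc2)c1I | intermediate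
6 | [3,4,5-tris(benzyloxy)phenyl]methanol | OCc1cc(OCc2ccccc2)c(OCc2ccccc2)c(OCc2ccccc2)c1 | intermediate
7 | 3,4,5-tris(benzyloxy)benzaldehyde | O=Cc1cc(OCc2ccccc2)c(OCc2ccccc2)c(OCc2ccccc2)c1 | intermediate
8 | 2-bromo-3,4,5-tris(benzyloxy)benzaldehyde | O=Cc1cc(OCc2ccccc2)c(OCc2ccccc2)c(OCc2ccccc2)c1Br | intermediate
9 | 2-bromo-3,4,5-tris(benzyloxy)benzaldehyde dimethyl acetal | COC(OC)c1cc(OCc2ccccc2)c(OCc2ccccc2)c(OCc2ccccc2)c1Br | intermediate
10 | phenyl 1-thio-β-D-glucopyranoside | OC[C@H]1O[C@@H](Sc2ccccc2)[C@H](O)[C@@H](O)[C@@H]1O | starting material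
11 | phenyl 4,6-O-(R)-benzylidene-1-thio-β-D-glucopyranoside | O3C[C@H]1O[C@@H](Sc2ccccc2)[C@H](O)[C@@H](O)[C@@H]1O[C@@H]3c4ccccc4 | intermediate
12 | 2-O-benzyl derivative of 11 | O3C[C@H]1O[C@@H](Sc2ccccc2)[C@H](OCc5ccccc5)[C@@H](O)[C@@H]1O[C@@H]3c4ccccc4 | intermediate
13 | 3-O-TBS derivative of 12 | O3C[C@H]1O[C@@H](Sc2ccccc2)[C@H](OCc5ccccc5)[C@@H](O[Si](C)(C)C(C)(C)C)[C@@H]1O[C@@H]3c4ccccc4 | intermediate
14 | 2-O-benzyl-3-O-TBS-4,6-O-benzylidene-D-glucopyranose | O3C[C@H]1OC(O)[C@H](OCc5ccccc5)[C@@H](O[Si](C)(C)C(C)(C)C)[C@@H]1O[C@@H]3c4ccccc4 | intermediate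
15 | C-aryl glucitol diol (C1 epimers) | COC(OC)c1cc(OCc8ccccc8)c(OCc8ccccc8)c(OCc8ccccc8)c1C(O)[C@H](OCc8ccccc8)[C@@H](O[Si](C)(C)C(C)(C)C)[C@H]2[C@H](O)CO[C@@H](c5ccccc5)O2 | intermediate
16 | 5-O-(tribenzylgalloyl) ester of 15 | COC(OC)c1cc(OCc8ccccc8)c(OCc8ccccc8)c(OCc8ccccc8)c1C(O)[C@H](OCc8ccccc8)[C@@H](O[Si](C)(C)C(C)(C)C)[C@H]2[C@H](OC(=O)c3cc(OCc8ccccc8)c(OCc8ccccc8)c(OCc8ccccc8)c3)CO[C@@H](c5ccccc5)O2 | intermediate
17 | C1 aryl ketone | COC(OC)c1cc(OCc8ccccc8)c(OCc8ccccc8)c(OCc8ccccc8)c1C(=O)[C@H](OCc8ccccc8)[C@@H](O[Si](C)(C)C(C)(C)C)[C@H]2[C@H](OC(=O)c3cc(OCc8ccccc8)c(OCc8ccccc8)c(OCc8ccccc8)c3)CO[C@@H](c5ccccc5)O2 | intermediate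
18 | (1S)-alcohol | COC(OC)c1cc(OCc8ccccc8)c(OCc8ccccc8)c(OCc8ccccc8)c1[C@H](O)[C@H](OCc8ccccc8)[C@@H](O[Si](C)(C)C(C)(C)C)[C@H]2[C@H](OC(=O)c3cc(OCc8ccccc8)c(OCc8ccccc8)c(OCc8ccccc8)c3)CO[C@@H](c5ccccc5)O2 | intermediate
19 | C1-OBn ether | COC(OC)c1cc(OCc8ccccc8)c(OCc8ccccc8)c(OCc8ccccc8)c1[C@H](OCc8ccccc8)[C@H](OCc8ccccc8)[C@@H](O[Si](C)(C)C(C)(C)C)[C@H]2[C@H](OC(=O)c3cc(OCc8ccccc8)c(OCc8ccccc8)c(OCc8ccccc8)c3)CO[C@@H](c5ccccc5)O2 | intermediate
20 | ring-C aldehyde | O=Cc1cc(OCc8ccccc8)c(OCc8ccccc8)c(OCc8ccccc8)c1[C@H](OCc8ccccc8)[C@H](OCc8ccccc8)[C@@H](O[Si](C)(C)C(C)(C)C)[C@H]2[C@H](OC(=O)c3cc(OCc8ccccc8)c(OCc8ccccc8)c(OCc8ccccc8)c3)CO[C@@H](c5ccccc5)O2 | intermediate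
21 | ring-C carboxylic acid | OC(=O)c1cc(OCc8ccccc8)c(OCc8ccccc8)c(OCc8ccccc8)c1[C@H](OCc8ccccc8)[C@H](OCc8ccccc8)[C@@H](O[Si](C)(C)C(C)(C)C)[C@H]2[C@H](OC(=O)c3cc(OCc8ccccc8)c(OCc8ccccc8)c(OCc8ccccc8)c3)CO[C@@H](c5ccccc5)O2 | intermediate
22 | ring-C benzyl ester | O=C(OCc8ccccc8)c1cc(OCc8ccccc8)c(OCc8ccccc8)c(OCc8ccccc8)c1[C@H](OCc8ccccc8)[C@H](OCc8ccccc8)[C@@H](O[Si](C)(C)C(C)(C)C)[C@H]2[C@H](OC(=O)c3cc(OCc8ccccc8)c(OCc8ccccc8)c(OCc8ccccc8)c3)CO[C@@H](c5ccccc5)O2 | intermediate
23 | 3-OH compound | O=C(OCc8ccccc8)c1cc(OCc8ccccc8)c(OCc8ccccc8)c(OCc8ccccc8)c1[C@H](OCc8ccccc8)[C@H](OCc8ccccc8)[C@@H](O)[C@H]2[C@H](OC(=O)c3cc(OCc8ccccc8)c(OCc8ccccc8)c(OCc8ccccc8)c3)CO[C@@H](c5ccccc5)O2 | intermediate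
24 | NHTP precursor | O=C(OCc8ccccc8)c1cc(OCc8ccccc8)c(OCc8ccccc8)c(OCc8ccccc8)c1[C@H](OCc8ccccc8)[C@H](OCc8ccccc8)[C@@H](OC(=O)c3cc(OCc8ccccc8)c(OCc8ccccc8)c(OCc8ccccc8)c3)[C@H]2[C@H](OC(=O)c4cc(OCc8ccccc8)c(OCc8ccccc8)c(OCc8ccccc8)c4)CO[C@@H](c5ccccc5)O2 | intermediate
25 | NHTP macrocycle | O=C(OCc8ccccc8)c1c(-c3c(C(=O)O%10)c(-c4c(C(=O)O%11)cc(OCc8ccccc8)c(OCc8ccccc8)c4OCc8ccccc8)c(OCc8ccccc8)c(OCc8ccccc8)c3OCc8ccccc8)c(OCc8ccccc8)c(OCc8ccccc8)c(OCc8ccccc8)c1[C@H](OCc8ccccc8)[C@H](OCc8ccccc8)[C@@H]%10[C@H]2[C@H]%11CO[C@@H](c5ccccc5)O2 | intermediate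
26 | 4,6-diol | O=C(OCc8ccccc8)c1c(-c3c(C(=O)O%10)c(-c4c(C(=O)O%11)cc(OCc8ccccc8)c(OCc8ccccc8)c4OCc8ccccc8)c(OCc8ccccc8)c(OCc8ccccc8)c3OCc8ccccc8)c(OCc8ccccc8)c(OCc8ccccc8)c(OCc8ccccc8)c1[C@H](OCc8ccccc8)[C@H](OCc8ccccc8)[C@@H]%10[C@H](O)[C@H]%11CO | intermediate
27 | bis(2-iodogalloyl) diester | O=C(OCc8ccccc8)c1c(-c3c(C(=O)O%10)c(-c4c(C(=O)O%11)cc(OCc8ccccc8)c(OCc8ccccc8)c4OCc8ccccc8)c(OCc8ccccc8)c(OCc8ccccc8)c3OCc8ccccc8)c(OCc8ccccc8)c(OCc8ccccc8)c(OCc8ccccc8)c1[C@H](OCc8ccccc8)[C@H](OCc8ccccc8)[C@@H]%10[C@H](OC(=O)c6cc(OCc8ccccc8)c(OCc8ccccc8)c(OCc8ccccc8)c6I)[C@H]%11COC(=O)c6cc(OCc8ccccc8)c(OCc8ccccc8)c(OCc8ccccc8)c6I | intermediate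
28 | perbenzylated target | O=C(OCc8ccccc8)c1c(-c3c(C(=O)O%10)c(-c4c(C(=O)O%11)cc(OCc8ccccc8)c(OCc8ccccc8)c4OCc8ccccc8)c(OCc8ccccc8)c(OCc8ccccc8)c3OCc8ccccc8)c(OCc8ccccc8)c(OCc8ccccc8)c(OCc8ccccc8)c1[C@H](OCc8ccccc8)[C@H](OCc8ccccc8)[C@@H]%10[C@H](OC(=O)c6cc(OCc8ccccc8)c(OCc8ccccc8)c(OCc8ccccc8)c6-c7c(C(=O)O%12)cc(OCc8ccccc8)c(OCc8ccccc8)c7OCc8ccccc8)[C@H]%11C%12 | intermediate
29 | target | O=C1OC[C@H]2OC(=O)c3cc(O)c(O)c(O)c3-c3c(O)c(O)c(O)c4c3C(=O)O[C@H]([C@@H](O)[C@@H](O)c3c(O)c(O)c(O)c-4c3C(=O)O)[C@@H]2OC(=O)c2cc(O)c(O)c(O)c2-c2c1cc(O)c(O)c2O | target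

**Totals:** 27 steps; longest linear sequence 20 steps (methyl gallate → 2 → 6 → 7 → 8 → 9 → 15 → … → 29).

**Three steps most likely to fail**
1. **Step 23 (new Pd-catalysed double dehydrogenative macrocyclisation).** The risks are low reactivity of ester-deactivated perbenzyloxyarene C–H bonds, wrong ring pairings, and strain in the 10-membered B/C ring. Fallback using known chemistry: replace the C–H partners with halides, acylating O5 with 5 and O3 with a 2,6-diiodo tribenzyloxybenzoate, and building ring C with an ortho iodide, then close both biaryls by sequential Cu-mediated intramolecular Ullmann couplings, as in Step 26.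
2. **Step 16 (C1 stereocontrol by chelation-controlled reduction of a hindered di-ortho-substituted aryl ketone).** Selectivity could be low because of competing chelation by O3 and the ester. Fallback: make the reduction catalyst-controlled by Noyori asymmetric transfer hydrogenation of 17 with RuCl(TsDPEN)(p-cymene) (the antipode that furnishes the (1S) alcohol) and HCO2H/Et3N; alternatively take the (1R) alcohol from Step 13 and invert it by Mitsunobu with p-nitrobenzoic acid followed by methanolysis.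
3. **Step 25 (esterifying the hindered O4 of the NHTP macrocycle) with the subsequent HHDP Ullmann.** Fallback: reverse the order of macrocycle formation. Remove the benzylidene early, install the 4,6-bis(2-iodogalloyl) esters on the 3-OTBS stage and close the HHDP by Ullmann, then desilylate, acylate O3 and run the Pd step last.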